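**Retrosynthetic overview**

1. Atom numbers follow abietane numbering: ring A = C1–C5 + C10, ring B = C5–C10, C18 = acid carbon on C4, C14 = acid carbon on C8, C11–C13 = chain on C9.
2. Both rings come from one radical cascade of an acyclic tertiary α-bromo ester: ring A closes first (C4–C5), then ring B (C9–C10); loss of acetate from C7 then places C7=C8.
3. The cascade substrate is cut at C7–C8 (hydroalumination of an ynoate, then aldol with an aldehyde); this also fixes the Z-alkene that controls C9.
4. Aldehyde half: C3–C4 by ester enolate alkylation, E-C5=C10 by alkyne carboalumination, C5–C6 by oxirane opening. Ynoate half: enolate propargylation, ketalisation, carboxylation.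
5. Absolute configuration by chromatographic resolution of the racemic bicyclic diester; the last step is global acid deprotection.

Assumption: the radical cascade has no enantio-determining element, so the bicyclic diester 23 is made as a racemate and the single enantiomer is secured by resolution in step 10.

**Route**

Step 1
Reactants: 1 5-chloropent-1-yne; 2 oxirane
Product: 4 (3E)-7-chloro-4-methylhept-3-en-1-ol, via alkenylalane 3 (not isolated)
Conditions: Me3Al, Cp2ZrCl2 (cat.), CH2Cl2, 0 °C → rt; evaporate; nBuLi, THF/hexane, −30 °C; then 2, −30 → 0 °C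
Reagents that add atoms: trimethylaluminium, C[Al](C)C
Why: Zirconium-catalysed syn-carboalumination (Negishi carboalumination) puts methyl on the internal carbon and aluminium on the terminal carbon cis to it, and the derived alanate opens oxirane with retention, so the E-trisubstituted C5=C10 alkene is fixed here.

Step 2
Reactants: 4 (3E)-7-chloro-4-methylhept-3-en-1-ol; 5 tert-butyl propanoate
Product: 7 tert-butyl (6E)-9-hydroxy-2,6-dimethylnon-6-enoate (racemic), via lithium enolate 6 (not isolated)
Conditions: 5, LiN(iPr)2 (2.2 equiv), THF, −78 °C; then 4, NaI (0.2 equiv), DMPU, −78 °C → rt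
Reagents that add atoms: none
Why: Ester enolate alkylation (SN2, iodide catalysis) forms C3–C4, and the lithium alkoxide of 4 is a spectator because O-alkylation by lithium alkoxides is much slower than C-alkylation by the enolate.

Step 3
Reactants: 7 tert-butyl (6E)-9-hydroxy-2,6-dimethylnon-6-enoate
Product: 9 tert-butyl (6E)-2-bromo-9-hydroxy-2,6-dimethylnon-6-enoate (racemic), via dilithio alkoxide enolate 8 (not isolated)
Conditions: LiN(iPr)2 (2.2 equiv), THF, −78 → −40 °C; then CBr4, −78 °C
Reagents that add atoms: tetrabromomethane, BrC(Br)(Br)Br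
Why: Electrophilic α-bromination of the tertiary ester enolate installs the radical precursor, and the C4 configuration is irrelevant because this carbon later becomes a planar radical.

Step 4
Reactants: 9 tert-butyl (6E)-2-bromo-9-hydroxy-2,6-dimethylnon-6-enoate
Product: 10 tert-butyl (6E)-2-bromo-2,6-dimethyl-9-oxonon-6-enoate (racemic)
Conditions: Dess–Martin periodinane, NaHCO3, CH2Cl2, 0 °C; used at once
Reagents that add atoms: none
Why: Buffered Dess–Martin oxidation gives the β,γ-unsaturated aldehyde without moving the C5=C10 double bond into conjugation and leaves the tertiary bromide untouched.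

Step 5
Reactants: 11 3-methylbutan-2-one; 12 3-bromoprop-1-yne
Product: 14 2-methylhept-6-yn-3-one, via lithium enolate 13 (not isolated)
Conditions: LiN(iPr)2, THF, −78 °C; then 12, −78 → 0 °C
Reagents that add atoms: none
Why: Kinetic deprotonation at the methyl group followed by SN2 enolate alkylation gives the C9–C13 chain with the isopropyl ketone in place.

Step 6
Reactants: 14 2-methylhept-6-yn-3-one; 15 ethane-1,2-diol
Product: 16 2-(but-3-yn-1-yl)-2-(propan-2-yl)-1,3-dioxolane
Conditions: TsOH·H2O (cat.), PhH, reflux, Dean–Stark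
Reagents that add atoms: none
Why: Acid-catalysed ketalisation with azeotropic removal of water masks the ketone against iBu2AlH in step 8.

Step 7
Reactants: 16 2-(but-3-yn-1-yl)-2-(propan-2-yl)-1,3-dioxolane
Product: 18 tert-butyl 5-[2-(propan-2-yl)-1,3-dioxolan-2-yl]pent-2-ynoate, via lithium acetylide 17 (not isolated)
Conditions: nBuLi, THF, −78 °C; then Boc2O, −78 → 0 °C
Reagents that add atoms: di-tert-butyl dicarbonate, CC(C)(C)OC(=O)OC(=O)OC(C)(C)C
Why: C-acylation of the lithium acetylide (acetylide carboxylation) gives the tert-butyl ynoate, and the ketal is inert to nBuLi.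

Step 8
Reactants: 18 tert-butyl 5-[2-(propan-2-yl)-1,3-dioxolan-2-yl]pent-2-ynoate; 10 tert-butyl (6E)-2-bromo-2,6-dimethyl-9-oxonon-6-enoate
Product: 21 di-tert-butyl (2Z,5E)-3-acetoxy-10-bromo-6,10-dimethyl-2-{3-[2-(propan-2-yl)-1,3-dioxolan-2-yl]propylidene}undec-5-enedioate (diastereomer mixture), via vinylalane 19 (not isolated), via aluminium alkoxide 20 (not isolated)
Conditions: iBu2AlH, N-methylmorpholine N-oxide, THF, 0 °C, then 18; then 10, 0 °C → rt; then Ac2O, pyridine, DMAP (cat.), rt
Reagents that add atoms: acetic anhydride, CC(=O)OC(C)=O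
Why: Hydroalumination of the ynoate (vinylalumination) is a syn-addition that places aluminium on the α-carbon cis to the vinylic hydrogen, so aldol addition to 10 gives only the Z-alkene (C11 cis to the ester, trans to C7), and the aluminium alkoxide is acetylated in the same flask; the C7 configuration is irrelevant because C7 becomes sp2.

Step 9
Reactants: 21 di-tert-butyl (2Z,5E)-3-acetoxy-10-bromo-6,10-dimethyl-2-{3-[2-(propan-2-yl)-1,3-dioxolan-2-yl]propylidene}undec-5-enedioate
Product: 23 racemic di-tert-butyl 13,13-(ethylenedioxy)-13,14-seco-abiet-7-ene-14,18-dioate, via acetoxy ester 22 (not isolated)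
Conditions: (Me3Si)3SiH (slow addition), AIBN (cat.), PhMe (0.005 M), 80 °C; then DBU, 80 °C
Reagents that add atoms: none
Why: Proposed new method: bromine abstraction gives the tertiary α-ester radical at C4, which closes ring A by 6-endo attack on C5 of the E-alkene through a chair (the planar ester takes the pseudo-equatorial site so that its in-plane oxygen eclipses a C3–H and not the C2 chain, allylic 1,3-strain, giving 4α-ester and 4β-methyl, while the E geometry gives the trans ring fusion with 5α-H and 10β-methyl), the tertiary C10 radical then closes ring B by 6-endo conjugate addition to C9 of the Z-enoate (chair with C11 equatorial, hence 9β side chain and 9α-H), hydrogen transfer from the silane gives 22 and DBU removes acetate by E1cB to place C7=C8, the closest known reactions being the 6-endo/6-endo radical polyene cyclisations of α-carbonyl radicals (trivalent manganese or tin hydride mediated) and radical additions to Morita–Baylis–Hillman acetates followed by loss of acetate.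

Step 10
Reactants: 23 racemic di-tert-butyl 13,13-(ethylenedioxy)-13,14-seco-abiet-7-ene-14,18-dioate
Product: 24 di-tert-butyl (1R,4aS,5R,8aR)-1,4a-dimethyl-5-{2-[2-(propan-2-yl)-1,3-dioxolan-2-yl]ethyl}-1,2,3,4,4a,5,8,8a-octahydronaphthalene-1,6-dicarboxylate
Conditions: preparative SFC, amylose tris(3,5-dimethylphenylcarbamate) stationary phase, CO2/iPrOH
Reagents that add atoms: none
Why: Chromatographic resolution on a chiral stationary phase separates the two enantiomers of 23 and delivers the one with the configuration of the target.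

Step 11
Reactants: 24 di-tert-butyl (1R,4aS,5R,8aR)-1,4a-dimethyl-5-{2-[2-(propan-2-yl)-1,3-dioxolan-2-yl]ethyl}-1,2,3,4,4a,5,8,8a-octahydronaphthalene-1,6-dicarboxylate
Product: 25 (1R,4aS,5R,8aR)-1,4a-dimethyl-5-(4-methyl-3-oxopentyl)-1,2,3,4,4a,5,8,8a-octahydronaphthalene-1,6-dicarboxylic acid
Conditions: CF3CO2H/CH2Cl2 (1:1), rt; then H2O, rt
Reagents that add atoms: water, O
Why: Acidolysis of both tert-butyl esters (loss of 2-methylpropene) and acid-catalysed ketal hydrolysis unmask the diacid and the ketone without touching a stereocentre or moving the conjugated C7=C8 bond.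

**Compound list**

1 | 5-chloropent-1-yne | ClCCCC#C | starting material
2 | oxirane | C1CO1 | starting material
3 | dimethyl[(1E)-5-chloro-2-methylpent-1-en-1-yl]alumane (alkenylalane, Al cis to methyl) | C[Al](C)/C=C(\C)CCCCl | intermediate
4 | (3E)-7-chloro-4-methylhept-3-en-1-ol | OCC/C=C(\C)CCCCl | intermediate
5 | tert-butyl propanoate | CCC(=O)OC(C)(C)C | starting material
6 | lithium 1-tert-butoxyprop-1-en-1-olate (lithium enolate of 5) | CC=C(O[Li])OC(C)(C)C | intermediate
7 | tert-butyl (6E)-9-hydroxy-2,6-dimethylnon-6-enoate (racemic) | CC(C(=O)OC(C)(C)C)CCC/C(C)=C/CCO | intermediate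
8 | dilithio alkoxide enolate of 7 (6E) | [Li]OCC/C=C(\C)CCCC(C)=C(O[Li])OC(C)(C)C | intermediate
9 | tert-butyl (6E)-2-bromo-9-hydroxy-2,6-dimethylnon-6-enoate (racemic) | CC(Br)(C(=O)OC(C)(C)C)CCC/C(C)=C/CCO | intermediate
10 | tert-butyl (6E)-2-bromo-2,6-dimethyl-9-oxonon-6-enoate (racemic) | CC(Br)(C(=O)OC(C)(C)C)CCC/C(C)=C/CC=O | intermediate
11 | 3-methylbutan-2-one | CC(C)C(C)=O | starting material
12 | 3-bromoprop-1-yne | C#CCBr | starting material
13 | lithium 3-methylbut-1-en-2-olate (kinetic enolate of 11) | C=C(O[Li])C(C)C | intermediate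
14 | 2-methylhept-6-yn-3-one | CC(C)C(=O)CCC#C | intermediate
15 | ethane-1,2-diol | OCCO | starting material
16 | 2-(but-3-yn-1-yl)-2-(propan-2-yl)-1,3-dioxolane | CC(C)C1(CCC#C)OCCO1 | intermediate
17 | lithium acetylide of 16 | [Li]C#CCCC1(C(C)C)OCCO1 | intermediate
18 | tert-butyl 5-[2-(propan-2-yl)-1,3-dioxolan-2-yl]pent-2-ynoate | CC(C)C1(CCC#CC(=O)OC(C)(C)C)OCCO1 | intermediate
19 | tert-butyl (2E)-2-[bis(2-methylpropyl)alumanyl]-5-[2-(propan-2-yl)-1,3-dioxolan-2-yl]pent-2-enoate (vinylalane, Al cis to the vinylic H) | CC(C)C[Al](CC(C)C)/C(C(=O)OC(C)(C)C)=C/CCC1(C(C)C)OCCO1 | intermediate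
20 | bis(2-methylpropyl)aluminium alkoxide of di-tert-butyl (2Z,5E)-10-bromo-3-hydroxy-6,10-dimethyl-2-{3-[2-(propan-2-yl)-1,3-dioxolan-2-yl]propylidene}undec-5-enedioate | CC(Br)(C(=O)OC(C)(C)C)CCC/C(C)=C/CC(O[Al](CC(C)C)CC(C)C)/C(C(=O)OC(C)(C)C)=C/CCC1(C(C)C)OCCO1 | intermediate
21 | di-tert-butyl (2Z,5E)-3-acetoxy-10-bromo-6,10-dimethyl-2-{3-[2-(propan-2-yl)-1,3-dioxolan-2-yl]propylidene}undec-5-enedioate (mixture at C3 and C10, each racemic) | CC(Br)(C(=O)OC(C)(C)C)CCC/C(C)=C/CC(OC(C)=O)/C(C(=O)OC(C)(C)C)=C/CCC1(C(C)C)OCCO1 | intermediate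
22 | di-tert-butyl 7-acetoxy-13,13-(ethylenedioxy)-13,14-seco-abietane-14,18-dioate (racemic; 4α-ester, 4β-CH3, 5α-H, 9α-H, 10β-CH3; mixture at C7 and C8; one enantiomer drawn) | CC(C)C3(OCCO3)CC[C@H]1C(C(=O)OC(C)(C)C)C(OC(C)=O)C[C@@H]2[C@]1(C)CCC[C@@]2(C)C(=O)OC(C)(C)C | intermediate
23 | racemic di-tert-butyl 13,13-(ethylenedioxy)-13,14-seco-abiet-7-ene-14,18-dioate (trans-decalin; 4α-ester, 4β-CH3, 5α-H, 9α-H, 10β-CH3, and its mirror image) | CC(C)C3(OCCO3)CC[C@H]1C(C(=O)OC(C)(C)C)=CC[C@@H]2[C@]1(C)CCC[C@@]2(C)C(=O)OC(C)(C)C.CC(C)C3(OCCO3)CC[C@@H]1C(C(=O)OC(C)(C)C)=CC[C@H]2[C@@]1(C)CCC[C@]2(C)C(=O)OC(C)(C)C | intermediate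
24 | di-tert-butyl (1R,4aS,5R,8aR)-1,4a-dimethyl-5-{2-[2-(propan-2-yl)-1,3-dioxolan-2-yl]ethyl}-1,2,3,4,4a,5,8,8a-octahydronaphthalene-1,6-dicarboxylate | CC(C)C3(OCCO3)CC[C@H]1C(C(=O)OC(C)(C)C)=CC[C@@H]2[C@]1(C)CCC[C@@]2(C)C(=O)OC(C)(C)C | intermediate
25 | (1R,4aS,5R,8aR)-1,4a-dimethyl-5-(4-methyl-3-oxopentyl)-1,2,3,4,4a,5,8,8a-octahydronaphthalene-1,6-dicarboxylic acid (13-oxo-13,14-seco-abiet-7-ene-14,18-dioic acid; 4α-CO2H, 4β-CH3, 5α-H, 9α-H, 10β-CH3) | CC(C)C(=O)CC[C@H]1C(C(=O)O)=CC[C@@H]2[C@]1(C)CCC[C@@]2(C)C(=O)O | target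

**Totals**

Total step count: 11. Longest linear sequence: 8 steps (steps 1, 2, 3, 4, 8, 9, 10, 11).

**Steps most likely to fail**

Step 9 (radical bicyclisation). The C4 or C10 radical may be reduced by the silane before it cyclises, and the facial arrangement at C4 rests on a conformational argument, not on precedent. Fallback: setting out from 21, a hydrogen-donor-free atom-transfer cyclisation (CuBr with tris(2-pyridylmethyl)amine, catalytic, MeCN/PhMe, 60 °C) runs the same 6-endo/6-endo cascade and ends by bromine transfer to C8, giving the bicyclic 8-bromo-7-acetoxy diester F1. Zinc dust in AcOH/THF then removes bromide and acetate together (reductive β-elimination) and comes back to the route at 23.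

Step 8 (hydroalumination and aldol). The β,γ-unsaturated aldehyde 10 may enolise or be reduced by residual hydride. Fallback: setting out from 10, MgI2 and tert-butyl prop-2-ynoate in CH2Cl2 at 0 °C (iodo-aldol) give the (Z)-β-iodo allylic alcohol F2. Separately, 4-methylpent-1-en-3-one is converted with Me3SiCl/NaI and then ethane-1,2-diol into the β-iodo ketal 2-(2-iodoethyl)-2-(propan-2-yl)-1,3-dioxolane F3. The zinc reagent of F3 (Zn, LiCl, THF) is cross-coupled with F2 (Pd(PPh3)4, retention of alkene geometry) to give the allylic alcohol F4. Acetylation (Ac2O, DMAP) comes back to the route at 21.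

Step 2 (alkylation beside a free alkoxide). O-alkylation or sluggish C-alkylation may lower the yield. Fallback: setting out from 4, TBSCl/imidazole gives the silyl ether F5. Alkylation of enolate 6 with F5 (NaI, DMPU) gives the silyl-protected ester F6, and LiN(iPr)2 then CBr4 gives the silyl-protected bromo ester F7. HF·pyridine removes the silyl group and comes back to the route at 9.

**Further compounds**

F1 | step 9 | di-tert-butyl 7-acetoxy-8-bromo-13,13-(ethylenedioxy)-13,14-seco-abietane-14,18-dioate (racemic; ring stereocentres as in 23; mixture at C7 and C8; one enantiomer drawn) | CC(C)C3(OCCO3)CC[C@H]1C(Br)(C(=O)OC(C)(C)C)C(OC(C)=O)C[C@@H]2[C@]1(C)CCC[C@@]2(C)C(=O)OC(C)(C)C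
F2 | step 8 | di-tert-butyl (2Z,5E)-10-bromo-3-hydroxy-2-(iodomethylidene)-6,10-dimethylundec-5-enedioate (diastereomer mixture) | CC(Br)(C(=O)OC(C)(C)C)CCC/C(C)=C/CC(O)/C(C(=O)OC(C)(C)C)=C/I
F3 | step 8 | 2-(2-iodoethyl)-2-(propan-2-yl)-1,3-dioxolane | CC(C)C1(CCI)OCCO1
F4 | step 8 | di-tert-butyl (2Z,5E)-10-bromo-3-hydroxy-6,10-dimethyl-2-{3-[2-(propan-2-yl)-1,3-dioxolan-2-yl]propylidene}undec-5-enedioate (diastereomer mixture) | CC(Br)(C(=O)OC(C)(C)C)CCC/C(C)=C/CC(O)/C(C(=O)OC(C)(C)C)=C/CCC1(C(C)C)OCCO1
F5 | step 2 | tert-butyl{[(3E)-7-chloro-4-methylhept-3-en-1-yl]oxy}dimethylsilane | CC(C)(C)[Si](C)(C)OCC/C=C(\C)CCCCl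
F6 | step 2 | tert-butyl (6E)-9-[(tert-butyldimethylsilyl)oxy]-2,6-dimethylnon-6-enoate (racemic) | CC(C(=O)OC(C)(C)C)CCC/C(C)=C/CCO[Si](C)(C)C(C)(C)C
F7 | step 2 | tert-butyl (6E)-2-bromo-9-[(tert-butyldimethylsilyl)oxy]-2,6-dimethylnon-6-enoate (racemic) | CC(Br)(C(=O)OC(C)(C)C)CCC/C(C)=C/CCO[Si](C)(C)C(C)(C)C
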